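**Plan**
1. Locants used throughout: oxolane O1–C2(aryl)–C3(CH2OH)–C4(aroyl)–C5H2; the target is 2S,3R,4S with 2,3-trans and 3,4-trans substituents. The hydroxymethyl carbon on C3 is β to the C4 aryl ketone, so it can enter as the CH2 of a cyclopropane spanning C3–C4 of a 2,5-dihydrofuran-3-yl aryl ketone and be released by breaking only its bond to C4.
2. Retrosynthetic cuts, in order: the two O–benzyl bonds; C3–CH2 together with a temporary C4–CH2 bond (sulfoxonium ylide on the C3=C4 enone); C3=C4 (ring-closing metathesis); C4–C(=O) (vinyllithium plus aldehyde, then oxidation); O1–C5 (Williamson ether); C2–C3 (vinyl Grignard).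
3. Forward: one aldehyde supplies both aryl rings. The open chain is joined as carbinol → 2-bromoallyl ether → dienyl enone, metathesis closes the oxolane as its 2,5-dihydro form, the ylide fuses on the cyclopropane, and iodide opening plus hydrolysis frees CH2OH.
4. Stereochemistry: C2 from lipase resolution of the aryl vinyl carbinol; C3 from ylide attack anti to the C2 aryl group; C4 from base equilibration to the trans ketone.

Key step: step 7

Remark (assumption): CAL-B is taken to acylate the R enantiomer of the aryl vinyl carbinol, as it does for 1-aryl secondary alcohols in general, so the S alcohol is the one recovered.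

**Route**

Step 1
Reactants: 1 3-(benzyloxy)-4-methoxybenzaldehyde; 2 vinylmagnesium bromide
Product: 3 rac-1-[3-(benzyloxy)-4-methoxyphenyl]prop-2-en-1-ol
Conditions: THF, 0 °C; then H2O
Reagents that add atoms: vinylmagnesium bromide (2), C=C[Mg]Br
Why: Grignard 1,2-addition of a vinyl nucleophile to an aromatic aldehyde forms the C2–C3 bond and the (still racemic) C2 carbinol centre.

Step 2
Reactants: 3 rac-1-[3-(benzyloxy)-4-methoxyphenyl]prop-2-en-1-ol
Product: 4 (1S)-1-[3-(benzyloxy)-4-methoxyphenyl]prop-2-en-1-ol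
Conditions: Novozym 435 (immobilised CAL-B), vinyl acetate, MTBE, 30 °C, taken slightly past half conversion; chromatography
Reagents that add atoms: none
Why: Lipase-catalysed kinetic resolution by enantioselective transesterification should acylate the R alcohol (aryl as large group, vinyl as medium group) and leave the S alcohol, which fixes C2.

Step 3
Reactants: 4 (1S)-1-[3-(benzyloxy)-4-methoxyphenyl]prop-2-en-1-ol; 5 2,3-dibromoprop-1-ene
Product: 7 2-(benzyloxy)-4-{(1S)-1-[(2-bromoprop-2-en-1-yl)oxy]prop-2-en-1-yl}-1-methoxybenzene, via sodium alkoxide 6 (not isolated)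
Conditions: NaH, THF, 0 °C; then 5, cat. Bu4NI, 0 °C → rt
Reagents that add atoms: 2,3-dibromoprop-1-ene (5), C=C(Br)CBr
Why: Williamson etherification by SN2 at the allylic CH2Br (the vinylic bromide is inert) forms the O1–C5 bond without touching the C2–O bond, so the configuration is kept.

Step 4
Reactants: 7 2-(benzyloxy)-4-{(1S)-1-[(2-bromoprop-2-en-1-yl)oxy]prop-2-en-1-yl}-1-methoxybenzene; 1 3-(benzyloxy)-4-methoxybenzaldehyde
Product: 9 1-[3-(benzyloxy)-4-methoxyphenyl]-2-[({(1S)-1-[3-(benzyloxy)-4-methoxyphenyl]prop-2-en-1-yl}oxy)methyl]prop-2-en-1-ol (both carbinol epimers), via 2-lithioallyl ether 8 (not isolated)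
Conditions: t-BuLi (2.1 equiv), Et2O, −78 °C; then 1 in THF, −78 → 0 °C; then H2O
Reagents that add atoms: 3-(benzyloxy)-4-methoxybenzaldehyde (1), O=Cc1ccc(OC)c(OCc2ccccc2)c1
Why: Bromine–lithium exchange on a 2-bromoallyl ether is far faster at −78 °C than deprotonation of the C2–H or of a benzyl ether, and the resulting 2-lithioallyl ether adds 1,2 to the aldehyde to form the C4–C(carbonyl) bond; the new carbinol centre is removed in step 5.

Step 5
Reactants: 9 the diene alcohol
Product: 10 1-[3-(benzyloxy)-4-methoxyphenyl]-2-[({(1S)-1-[3-(benzyloxy)-4-methoxyphenyl]prop-2-en-1-yl}oxy)methyl]prop-2-en-1-one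
Conditions: Dess–Martin periodinane, CH2Cl2, 0 °C → rt
Reagents that add atoms: none
Why: Dess–Martin oxidation of a benzylic and allylic secondary alcohol gives the cross-conjugated aryl enone under nearly neutral conditions and merges both carbinol epimers.

Step 6
Reactants: 10 the dienyl enone
Product: 11 [3-(benzyloxy)-4-methoxyphenyl]{(5S)-5-[3-(benzyloxy)-4-methoxyphenyl]-2,5-dihydrofuran-3-yl}methanone
Conditions: Grubbs II (5 mol %), CH2Cl2 (0.01 M), 40 °C
Reagents that add atoms: none
Why: Ring-closing metathesis between the vinyl group (initiation site) and the 1,1-disubstituted enone alkene is a five-membered closure well established for 2-(allyloxymethyl)acrylates and related enones; ethylene loss drives it and the allylic C2 centre is not touched.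

Step 7
Reactants: 11 [3-(benzyloxy)-4-methoxyphenyl]{(5S)-5-[3-(benzyloxy)-4-methoxyphenyl]-2,5-dihydrofuran-3-yl}methanone; 12 trimethylsulfoxonium iodide
Product: 15 [3-(benzyloxy)-4-methoxyphenyl]{(1S,4S,5S)-4-[3-(benzyloxy)-4-methoxyphenyl]-3-oxabicyclo[3.1.0]hexan-1-yl}methanone (cyclopropane CH2 anti to the aryl group), via dimethylsulfoxonium methylide 13 (not isolated), via sulfoxonium enolate betaine 14 (not isolated)
Conditions: 12 (1.3 equiv), NaH (1.2 equiv), DMSO, rt, 30 min; then 11 in THF, rt
Reagents that add atoms: trimethylsulfoxonium iodide (12), C[S+](C)(C)=O.[I-] (its CH2 is delivered through ylide 13, C[S+](C)(=O)[CH2-])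
Why: The ylide adds reversibly to the carbonyl but productively in conjugate fashion to the β-carbon C3, giving enolate betaine 14, whose enolate carbon C4 then displaces dimethyl sulfoxide from the new CH2 group. This is the Corey–Chaykovsky cyclopropanation of a cyclic enone, here applied to a 3-aroyl-2,5-dihydrofuran. The three-membered ring closes 3-exo-tet and can only be cis-fused to the five-membered ring. The C3 configuration is set by the aryl group on the adjacent C2, which shields one face so that the CH2 arrives anti to it, and the C4 configuration follows from the cis fusion. The step needs conjugate rather than carbonyl addition, which the sulfoxonium (as opposed to sulfonium) ylide secures, and face selectivity, which the neighbouring C2 substituent secures. Keeping the salt in slight excess over NaH leaves only the weakly basic ylide in solution, which limits deprotonation at C2–H.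

Step 8
Reactants: 15 the 1-aroyl-4-aryl-3-oxabicyclo[3.1.0]hexane
Product: 17 [3-(benzyloxy)-4-methoxyphenyl]{(4S,5S)-5-[3-(benzyloxy)-4-methoxyphenyl]-4-(iodomethyl)oxolan-3-yl}methanone (epimers at the aroyl-bearing carbon), via iodomagnesium enolate 16 (not isolated)
Conditions: MgI2 (2 equiv), THF, 65 °C; then H2O, 0 °C
Reagents that add atoms: magnesium iodide, [Mg+2].[I-].[I-]
Why: Lewis acid and iodide homoconjugate opening of an aryl cyclopropyl ketone: magnesium activates the carbonyl and iodide attacks the unhindered cyclopropane CH2 in SN2 fashion, cleaving only the C4–CH2 bond, so C3 and its configuration are untouched, and protonation of the enolate gives C4 epimers that converge in step 10.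

Step 9
Reactants: 17 the iodomethyl ketone
Product: 18 [3-(benzyloxy)-4-methoxyphenyl]{(4R,5S)-5-[3-(benzyloxy)-4-methoxyphenyl]-4-(hydroxymethyl)oxolan-3-yl}methanone (epimers at the aroyl-bearing carbon)
Conditions: AgOCOCF3 (1.5 equiv), acetone–H2O (4:1), rt → 40 °C; then aq. NaHCO3
Reagents that add atoms: water, O
Why: Silver-assisted hydrolysis of a primary iodide with participation of the γ-ketone oxygen gives an aryl-stabilised five-membered oxocarbenium ion (the cation of the Cloke–Wilson manifold) that water captures and that collapses to the γ-hydroxy ketone; no base is present, so reclosure to the cyclopropane cannot occur.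

Step 10
Reactants: 18 the hydroxymethyl ketone as epimer mixture
Product: 19 [3-(benzyloxy)-4-methoxyphenyl]{(3S,4R,5S)-5-[3-(benzyloxy)-4-methoxyphenyl]-4-(hydroxymethyl)oxolan-3-yl}methanone
Conditions: K2CO3 (cat.), MeOH, rt
Reagents that add atoms: none
Why: Base-mediated epimerisation through the aryl ketone enolate at C4, the only enolisable stereocentre, should settle on the 3,4-trans isomer, in which the three ring substituents alternate faces; C2 and C3 carry no acidic hydrogen.

Step 11
Reactants: 19 the all-trans dibenzyl ether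
Product: 20 (3-hydroxy-4-methoxyphenyl)[(3S,4R,5S)-5-(3-hydroxy-4-methoxyphenyl)-4-(hydroxymethyl)oxolan-3-yl]methanone (CNP0234761.1)
Conditions: H2 (1 atm), 10 % Pd/C, EtOAc, rt, stopped when debenzylation is complete
Reagents that add atoms: none
Why: Hydrogenolysis of aryl benzyl ethers at 1 atm in EtOAc should be much faster than reduction of the electron-rich aryl ketone or cleavage of the cyclic benzylic C2–O1 bond, and the neutral conditions leave C4 unchanged.

**Compound list**
1 | 3-(benzyloxy)-4-methoxybenzaldehyde | O=Cc1ccc(OC)c(OCc2ccccc2)c1 | starting material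
2 | vinylmagnesium bromide | C=C[Mg]Br | starting material
3 | rac-1-[3-(benzyloxy)-4-methoxyphenyl]prop-2-en-1-ol | C=CC(O)c1ccc(OC)c(OCc2ccccc2)c1 | intermediate
4 | (1S)-1-[3-(benzyloxy)-4-methoxyphenyl]prop-2-en-1-ol | C=C[C@@H](c1ccc(OC)c(OCc2ccccc2)c1)O | intermediate
5 | 2,3-dibromoprop-1-ene | C=C(Br)CBr | starting material
6 | sodium (1S)-1-[3-(benzyloxy)-4-methoxyphenyl]prop-2-en-1-olate | C=C[C@@H](c1ccc(OC)c(OCc2ccccc2)c1)[O-].[Na+] | intermediate
7 | 2-(benzyloxy)-4-{(1S)-1-[(2-bromoprop-2-en-1-yl)oxy]prop-2-en-1-yl}-1-methoxybenzene | C=C[C@@H](c1ccc(OC)c(OCc2ccccc2)c1)OCC(Br)=C | intermediate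
8 | 2-lithioallyl ether (vinyllithium from 7) | C=C[C@@H](c1ccc(OC)c(OCc2ccccc2)c1)OCC([Li])=C | intermediate
9 | 1-[3-(benzyloxy)-4-methoxyphenyl]-2-[({(1S)-1-[3-(benzyloxy)-4-methoxyphenyl]prop-2-en-1-yl}oxy)methyl]prop-2-en-1-ol, both carbinol epimers | C=C[C@@H](c1ccc(OC)c(OCc2ccccc2)c1)OCC(=C)C(O)c1ccc(OC)c(OCc2ccccc2)c1 | intermediate
10 | 1-[3-(benzyloxy)-4-methoxyphenyl]-2-[({(1S)-1-[3-(benzyloxy)-4-methoxyphenyl]prop-2-en-1-yl}oxy)methyl]prop-2-en-1-one | C=C[C@@H](c1ccc(OC)c(OCc2ccccc2)c1)OCC(=C)C(=O)c1ccc(OC)c(OCc2ccccc2)c1 | intermediate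
11 | [3-(benzyloxy)-4-methoxyphenyl]{(5S)-5-[3-(benzyloxy)-4-methoxyphenyl]-2,5-dihydrofuran-3-yl}methanone | COc1ccc(C(=O)C2=C[C@@H](c3ccc(OC)c(OCc4ccccc4)c3)OC2)cc1OCc1ccccc1 | intermediate
12 | trimethylsulfoxonium iodide | C[S+](C)(C)=O.[I-] | starting material
13 | dimethylsulfoxonium methylide | C[S+](C)(=O)[CH2-] | intermediate
14 | sulfoxonium enolate betaine (ylide adduct at C3, CH2 anti to the C2 aryl) | COc1ccc(C([O-])=C2CO[C@H](c3ccc(OC)c(OCc4ccccc4)c3)[C@H]2C[S+](C)(C)=O)cc1OCc1ccccc1 | intermediate
15 | [3-(benzyloxy)-4-methoxyphenyl]{(1S,4S,5S)-4-[3-(benzyloxy)-4-methoxyphenyl]-3-oxabicyclo[3.1.0]hexan-1-yl}methanone | COc1ccc(C(=O)[C@]23CO[C@H](c4ccc(OC)c(OCc5ccccc5)c4)[C@H]2C3)cc1OCc1ccccc1 | intermediate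
16 | iodomagnesium enolate of 17 | COc1ccc(C(O[Mg]I)=C2CO[C@H](c3ccc(OC)c(OCc4ccccc4)c3)[C@H]2CI)cc1OCc1ccccc1 | intermediate
17 | [3-(benzyloxy)-4-methoxyphenyl]{(4S,5S)-5-[3-(benzyloxy)-4-methoxyphenyl]-4-(iodomethyl)oxolan-3-yl}methanone, epimers at the aroyl-bearing carbon | COc1ccc(C(=O)C2CO[C@H](c3ccc(OC)c(OCc4ccccc4)c3)[C@H]2CI)cc1OCc1ccccc1 | intermediate
18 | [3-(benzyloxy)-4-methoxyphenyl]{(4R,5S)-5-[3-(benzyloxy)-4-methoxyphenyl]-4-(hydroxymethyl)oxolan-3-yl}methanone, epimers at the aroyl-bearing carbon | COc1ccc(C(=O)C2CO[C@H](c3ccc(OC)c(OCc4ccccc4)c3)[C@H]2CO)cc1OCc1ccccc1 | intermediate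
19 | [3-(benzyloxy)-4-methoxyphenyl]{(3S,4R,5S)-5-[3-(benzyloxy)-4-methoxyphenyl]-4-(hydroxymethyl)oxolan-3-yl}methanone | COc1ccc(C(=O)[C@@H]2CO[C@H](c3ccc(OC)c(OCc4ccccc4)c3)[C@H]2CO)cc1OCc1ccccc1 | intermediate
20 | (3-hydroxy-4-methoxyphenyl)[(3S,4R,5S)-5-(3-hydroxy-4-methoxyphenyl)-4-(hydroxymethyl)oxolan-3-yl]methanone | COc1ccc(C(=O)[C@@H]2CO[C@H](c3ccc(OC)c(O)c3)[C@H]2CO)cc1O | target

**Summary**
Total steps: 11. Longest linear sequence: 11 steps (from aldehyde 1, which is also used a second time in step 4).

**Steps most likely to fail**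

Step 7 (key step). The ylide may attack C3 from both faces, or it may deprotonate C2–H (γ to the ketone), which would racemise C2 or move the double bond into conjugation with the ring oxygen. The fallback avoids base and sets out from diene alcohol 9. Ring-closing metathesis before the oxidation (Grubbs II, CH2Cl2, 40 °C) should give the dihydrofuranyl carbinol F1. A hydroxyl-directed Simmons–Smith cyclopropanation (Et2Zn, CH2I2, CH2Cl2, 0 °C) should then deliver the zinc carbenoid to the C3=C4 bond on the face away from the C2 aryl group and give the cyclopropyl carbinol F2. Dess–Martin oxidation of F2 returns to the route at 15.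

Step 8. The Lewis acid may ionise the electron-rich benzylic C2–O1 bond, iodide may attack C3 instead of the CH2 (ring expansion to an oxane), or the opening may stay incomplete. The fallback sets out from 15 and uses nickel(0)-catalysed borylative ring opening of the aryl cyclopropyl ketone (Ni(cod)2, N-heterocyclic carbene ligand, B2pin2, toluene, 50 °C; aqueous work-up). Oxidative addition at the less hindered C4–CH2 bond should give the γ-boryl ketone F3. Oxidation of the C–B bond with NaBO3·4H2O in THF–H2O returns to the route at 18, bypassing 17.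

Step 10. The equilibration may stall because the cis epimer is held as its cis-fused cyclic hemiketal, or the ring may open by retro-oxa-Michael reaction in methanolic carbonate. The fallback sets out from 18. The primary alcohol is silylated (TBSCl, imidazole, DMF) to the silyl ether F4, which cannot form a hemiketal. F4 is epimerised with DBU in toluene to the 3,4-trans silyl ether F5. Desilylation (TBAF buffered with AcOH, THF) returns to the route at 19.

**Further compounds**
F1 | step 7 | [3-(benzyloxy)-4-methoxyphenyl]{(5S)-5-[3-(benzyloxy)-4-methoxyphenyl]-2,5-dihydrofuran-3-yl}methanol, both carbinol epimers | COc1ccc(C(O)C2=C[C@@H](c3ccc(OC)c(OCc4ccccc4)c3)OC2)cc1OCc1ccccc1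
F2 | step 7 | [3-(benzyloxy)-4-methoxyphenyl]{4-[3-(benzyloxy)-4-methoxyphenyl]-3-oxabicyclo[3.1.0]hexan-1-yl}methanol, ring configuration as in 15, both carbinol epimers | COc1ccc(C(O)[C@]23CO[C@H](c4ccc(OC)c(OCc5ccccc5)c4)[C@H]2C3)cc1OCc1ccccc1
F3 | step 8 | γ-boryl ketone: pinacol boronate in place of the iodide of 17, epimers at the aroyl-bearing carbon | COc1ccc(C(=O)C2CO[C@H](c3ccc(OC)c(OCc4ccccc4)c3)[C@H]2CB5OC(C)(C)C(C)(C)O5)cc1OCc1ccccc1
F4 | step 10 | tert-butyldimethylsilyl ether of 18, epimers at the aroyl-bearing carbon | COc1ccc(C(=O)C2CO[C@H](c3ccc(OC)c(OCc4ccccc4)c3)[C@H]2CO[Si](C)(C)C(C)(C)C)cc1OCc1ccccc1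
F5 | step 10 | tert-butyldimethylsilyl ether of 19 (3,4-trans) | COc1ccc(C(=O)[C@@H]2CO[C@H](c3ccc(OC)c(OCc4ccccc4)c3)[C@H]2CO[Si](C)(C)C(C)(C)C)cc1OCc1ccccc1
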